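**Retrosynthetic overview**
1. Target 20 ← acetylation at C7, then release of the allylic alcohol, from the threo alcohol 18.
2. The C9 methyl of 18 ← the C9 carbonyl of aldol adduct 15 (imide → CH2OH → CH2OTs → CH3).
3. Key C7–C8 bond: Evans syn-glycolate boron aldol of 3,4,5-trimethoxybenzaldehyde 12 with the (aryloxy)acetyl oxazolidinone 11. It sets both stereocentres at once (syn-glycolate = threo).
4. 11 ← aryloxyacetic acid 8 + (S)-4-benzyl-1,3-oxazolidin-2-one 9; 8 ← syringaldehyde 1 by Wittig, DIBAL, O-alkylation, silylation and saponification.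
5. No ring is formed in the route: both arenes and the auxiliary ring are bought intact.

Assumption: the SMILES is read as the (7R,8R)-threo isomer (benzylic C7 and C8 both R) with an E side-chain alkene; TBS = tert-butyldimethylsilyl.

**Step 1**
Reactants: 1 syringaldehyde (4-hydroxy-3,5-dimethoxybenzaldehyde); 2 ethyl (triphenylphosphoranylidene)acetate
Product: 3 ethyl (E)-3-(4-hydroxy-3,5-dimethoxyphenyl)prop-2-enoate (ethyl sinapate)
Conditions: 2 (1.3 equiv), PhMe, 110 °C, 12 h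
Reagents that add atoms: none
Why: Wittig olefination with a stabilized ylide is E-selective and tolerates the free phenol, giving the cinnamate directly.

**Step 2**
Reactants: 3 ethyl sinapate
Product: 4 (E)-4-(3-hydroxyprop-1-en-1-yl)-2,6-dimethoxyphenol (sinapyl alcohol)
Conditions: DIBAL-H (4 equiv), PhMe, −78 → 0 °C; aq. Rochelle salt
Reagents that add atoms: none
Why: DIBAL-H reduces the conjugated ester 1,2 to the allylic alcohol without touching the alkene (ester reduction; one equivalent is consumed by the phenol).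

**Step 3**
Reactants: 4 sinapyl alcohol; 5 ethyl bromoacetate
Product: 6 ethyl 2-{4-[(E)-3-hydroxyprop-1-en-1-yl]-2,6-dimethoxyphenoxy}acetate
Conditions: K2CO3 (1.5 equiv), acetone, reflux, N2
Reagents that add atoms: none
Why: Williamson ether synthesis in which K2CO3 deprotonates only the phenol, so the bromoacetate alkylates O-4 chemoselectively and the allylic alcohol stays free.

**Step 4**
Reactants: 6 the hydroxy ester
Product: 7 ethyl 2-{4-[(E)-3-(tert-butyldimethylsilyloxy)prop-1-en-1-yl]-2,6-dimethoxyphenoxy}acetate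
Conditions: TBSCl, imidazole, DMF, 0 °C → rt
Reagents that add atoms: tert-butyldimethylsilyl chloride, CC(C)(C)[Si](C)(C)Cl
Why: Standard silyl protection of the only free hydroxyl masks the allylic alcohol for the enolate, hydride and acylation steps that follow.

**Step 5**
Reactants: 7 the silyl ether ester
Product: 8 2-{4-[(E)-3-(tert-butyldimethylsilyloxy)prop-1-en-1-yl]-2,6-dimethoxyphenoxy}acetic acid
Conditions: LiOH·H2O, THF/H2O 3:1, 0 °C → rt; cold 10% citric acid to pH 3–4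
Reagents that add atoms: lithium hydroxide, [Li+].[OH-]
Why: Saponification of an unhindered ethyl ester, with the TBS ether stable to LiOH and to brief mild acidification.

**Step 6**
Reactants: 8 the aryloxyacetic acid; 9 (S)-4-benzyl-1,3-oxazolidin-2-one
Product: 11 (S)-4-benzyl-3-(2-{4-[(E)-3-(tert-butyldimethylsilyloxy)prop-1-en-1-yl]-2,6-dimethoxyphenoxy}acetyl)-1,3-oxazolidin-2-one, via mixed pivalic anhydride 10 (not isolated)
Conditions: PivCl, Et3N, THF, −20 °C; then LiCl, 9, −20 °C → rt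
Reagents that add atoms: pivaloyl chloride, CC(C)(C)C(=O)Cl (its acyl group stays in 10 only)
Why: N-acylation of the oxazolidinone through a mixed anhydride (LiCl/Et3N method), with attack at the less hindered and more electrophilic aryloxyacetyl carbonyl.

**Step 7**
Reactants: 11 the glycolyl imide; 12 3,4,5-trimethoxybenzaldehyde
Product: 15 (S)-4-benzyl-3-[(2S,3R)-2-{4-[(E)-3-(tert-butyldimethylsilyloxy)prop-1-en-1-yl]-2,6-dimethoxyphenoxy}-3-hydroxy-3-(3,4,5-trimethoxyphenyl)propanoyl]-1,3-oxazolidin-2-one, via Z-dibutylboron enolate 13 (not isolated), via dibutylboron aldolate 14 (not isolated)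
Conditions: Bu2BOTf (1.2 equiv), i-Pr2NEt (1.4 equiv), CH2Cl2, −78 → 0 °C; 12, −78 → 0 °C; pH 7 buffer, MeOH, 30% H2O2, 0 °C
Reagents that add atoms: dibutylboron triflate, CCCCB(CCCC)OS(=O)(=O)C(F)(F)F (boron stays in 13 and 14 only)
Why: Evans syn-glycolate boron aldol in which the Z(O)-enolate adds through a closed Zimmerman–Traxler chair on the face away from the benzyl group, creating C7 and C8 together as the (2S,3R) syn adduct, which is the threo (7R,8R) array of the target.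

**Step 8**
Reactants: 15 the aldol adduct
Product: 16 (1R,2R)-2-{4-[(E)-3-(tert-butyldimethylsilyloxy)prop-1-en-1-yl]-2,6-dimethoxyphenoxy}-1-(3,4,5-trimethoxyphenyl)propane-1,3-diol
Conditions: LiBH4 (2.5 equiv), MeOH (1.1 equiv), THF, 0 °C; aq. NH4Cl
Reagents that add atoms: none
Why: Reductive cleavage of the N-acyl oxazolidinone by LiBH4 gives the primary alcohol and returns the auxiliary without touching either stereocentre (the change of the C8 descriptor from S to R is a CIP priority effect only).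

**Step 9**
Reactants: 16 the 1,3-diol
Product: 17 (2R,3R)-2-{4-[(E)-3-(tert-butyldimethylsilyloxy)prop-1-en-1-yl]-2,6-dimethoxyphenoxy}-3-hydroxy-3-(3,4,5-trimethoxyphenyl)propyl 4-methylbenzenesulfonate
Conditions: TsCl (1.15 equiv), pyridine, CH2Cl2, 0 → 4 °C (no DMAP)
Reagents that add atoms: p-toluenesulfonyl chloride, Cc1ccc(S(=O)(=O)Cl)cc1
Why: Chemoselective sulfonylation, since the primary hydroxyl reacts far faster with TsCl than the hindered secondary benzylic one.

**Step 10**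
Reactants: 17 the primary tosylate
Product: 18 (1R,2R)-2-{4-[(E)-3-(tert-butyldimethylsilyloxy)prop-1-en-1-yl]-2,6-dimethoxyphenoxy}-1-(3,4,5-trimethoxyphenyl)propan-1-ol
Conditions: LiEt3BH (4 equiv), THF, 0 °C → rt; H2O quench
Reagents that add atoms: none
Why: SN2 displacement of the primary tosylate by hydride (Super-Hydride reduction) turns C9 into the methyl group without involving the stereocentres.

**Step 11**
Reactants: 18 the threo alcohol
Product: 19 (1R,2R)-2-{4-[(E)-3-(tert-butyldimethylsilyloxy)prop-1-en-1-yl]-2,6-dimethoxyphenoxy}-1-(3,4,5-trimethoxyphenyl)propyl acetate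
Conditions: Ac2O, pyridine, DMAP (cat.), CH2Cl2, 0 °C → rt
Reagents that add atoms: acetic anhydride, CC(=O)OC(C)=O
Why: DMAP-catalysed O-acetylation of the secondary benzylic alcohol proceeds with retention because no bond to C7 is broken.

**Step 12**
Reactants: 19 the silyl-protected acetate
Product: 20 (1R,2R)-2-{4-[(E)-3-hydroxyprop-1-en-1-yl]-2,6-dimethoxyphenoxy}-1-(3,4,5-trimethoxyphenyl)propyl acetate (target)
Conditions: TBAF (1.5 equiv), AcOH (1.5 equiv), THF, 0 °C → rt
Reagents that add atoms: none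
Why: Fluoride desilylation buffered with acetic acid frees the allylic alcohol under near-neutral conditions, so the acetate neither cleaves nor migrates.

**Compound list**
1 | syringaldehyde (4-hydroxy-3,5-dimethoxybenzaldehyde) | COc1cc(C=O)cc(OC)c1O | starting material
2 | ethyl (triphenylphosphoranylidene)acetate | CCOC(=O)C=P(c1ccccc1)(c1ccccc1)c1ccccc1 | starting material
3 | ethyl (E)-3-(4-hydroxy-3,5-dimethoxyphenyl)prop-2-enoate | CCOC(=O)/C=C/c1cc(OC)c(O)c(OC)c1 | intermediate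
4 | (E)-4-(3-hydroxyprop-1-en-1-yl)-2,6-dimethoxyphenol (sinapyl alcohol) | COc1cc(/C=C/CO)cc(OC)c1O | intermediate
5 | ethyl bromoacetate | CCOC(=O)CBr | starting material
6 | ethyl 2-{4-[(E)-3-hydroxyprop-1-en-1-yl]-2,6-dimethoxyphenoxy}acetate | CCOC(=O)COc1c(OC)cc(/C=C/CO)cc1OC | intermediate
7 | ethyl 2-{4-[(E)-3-(tert-butyldimethylsilyloxy)prop-1-en-1-yl]-2,6-dimethoxyphenoxy}acetate | CCOC(=O)COc1c(OC)cc(/C=C/CO[Si](C)(C)C(C)(C)C)cc1OC | intermediate
8 | 2-{4-[(E)-3-(tert-butyldimethylsilyloxy)prop-1-en-1-yl]-2,6-dimethoxyphenoxy}acetic acid | OC(=O)COc1c(OC)cc(/C=C/CO[Si](C)(C)C(C)(C)C)cc1OC | intermediate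
9 | (S)-4-benzyl-1,3-oxazolidin-2-one | O=C1N[C@@H](Cc2ccccc2)CO1 | starting material
10 | mixed anhydride of 8 with pivalic acid | CC(C)(C)C(=O)OC(=O)COc1c(OC)cc(/C=C/CO[Si](C)(C)C(C)(C)C)cc1OC | intermediate
11 | (S)-4-benzyl-3-(2-{4-[(E)-3-(tert-butyldimethylsilyloxy)prop-1-en-1-yl]-2,6-dimethoxyphenoxy}acetyl)-1,3-oxazolidin-2-one | O=C(COc1c(OC)cc(/C=C/CO[Si](C)(C)C(C)(C)C)cc1OC)N1[C@@H](Cc2ccccc2)COC1=O | intermediate
12 | 3,4,5-trimethoxybenzaldehyde | COc1cc(C=O)cc(OC)c1OC | starting material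
13 | (Z)-O-dibutylboryl enolate of 11 (O–B and aryloxy cis) | CCCCB(CCCC)O/C(=C\Oc1c(OC)cc(/C=C/CO[Si](C)(C)C(C)(C)C)cc1OC)N1[C@@H](Cc2ccccc2)COC1=O | intermediate
14 | O-dibutylboryl aldolate of 15 (boron on the C7 oxygen) | COc1cc([C@@H](OB(CCCC)CCCC)[C@@H](C(=O)N3[C@@H](Cc4ccccc4)COC3=O)Oc2c(OC)cc(/C=C/CO[Si](C)(C)C(C)(C)C)cc2OC)cc(OC)c1OC | intermediate
15 | (S)-4-benzyl-3-[(2S,3R)-2-{4-[(E)-3-(tert-butyldimethylsilyloxy)prop-1-en-1-yl]-2,6-dimethoxyphenoxy}-3-hydroxy-3-(3,4,5-trimethoxyphenyl)propanoyl]-1,3-oxazolidin-2-one | COc1cc([C@@H](O)[C@@H](C(=O)N3[C@@H](Cc4ccccc4)COC3=O)Oc2c(OC)cc(/C=C/CO[Si](C)(C)C(C)(C)C)cc2OC)cc(OC)c1OC | intermediate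
16 | (1R,2R)-2-{4-[(E)-3-(tert-butyldimethylsilyloxy)prop-1-en-1-yl]-2,6-dimethoxyphenoxy}-1-(3,4,5-trimethoxyphenyl)propane-1,3-diol | COc1cc([C@@H](O)[C@@H](CO)Oc2c(OC)cc(/C=C/CO[Si](C)(C)C(C)(C)C)cc2OC)cc(OC)c1OC | intermediate
17 | (2R,3R)-2-{4-[(E)-3-(tert-butyldimethylsilyloxy)prop-1-en-1-yl]-2,6-dimethoxyphenoxy}-3-hydroxy-3-(3,4,5-trimethoxyphenyl)propyl 4-methylbenzenesulfonate | COc1cc([C@@H](O)[C@@H](COS(=O)(=O)c3ccc(C)cc3)Oc2c(OC)cc(/C=C/CO[Si](C)(C)C(C)(C)C)cc2OC)cc(OC)c1OC | intermediate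
18 | (1R,2R)-2-{4-[(E)-3-(tert-butyldimethylsilyloxy)prop-1-en-1-yl]-2,6-dimethoxyphenoxy}-1-(3,4,5-trimethoxyphenyl)propan-1-ol | COc1cc([C@@H](O)[C@@H](C)Oc2c(OC)cc(/C=C/CO[Si](C)(C)C(C)(C)C)cc2OC)cc(OC)c1OC | intermediate
19 | (1R,2R)-2-{4-[(E)-3-(tert-butyldimethylsilyloxy)prop-1-en-1-yl]-2,6-dimethoxyphenoxy}-1-(3,4,5-trimethoxyphenyl)propyl acetate | COc1cc([C@@H](OC(C)=O)[C@@H](C)Oc2c(OC)cc(/C=C/CO[Si](C)(C)C(C)(C)C)cc2OC)cc(OC)c1OC | intermediate
20 | (1R,2R)-2-{4-[(E)-3-hydroxyprop-1-en-1-yl]-2,6-dimethoxyphenoxy}-1-(3,4,5-trimethoxyphenyl)propyl acetate | COc1cc([C@@H](OC(C)=O)[C@@H](C)Oc2c(OC)cc(/C=C/CO)cc2OC)cc(OC)c1OC | target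

**Totals and risks**
Total step count: 12. Longest linear sequence: 12 steps (1 → 20); compounds 2, 5, 9 and 12 are bought.

Steps most likely to fail:

Step 7 (glycolate aldol). The bulky 2,6-dimethoxyphenoxy group may slow enolization or erode the diastereoselectivity. The fallback sets out from acid 8. It is coupled (EDC·HCl, DMAP, CH2Cl2) with (S)-4-benzyl-1,3-thiazolidine-2-thione to give the N-acyl thiazolidinethione F1. Its chlorotitanium enolate (TiCl4 1.05 equiv, i-Pr2NEt 1.1 equiv, N-methylpyrrolidinone 1 equiv, CH2Cl2, 0 °C, then 12 at −78 → 0 °C) reacts through the non-chelated transition state to give the Evans-syn thiazolidinethione aldol adduct F2, which has the same (2S,3R) configuration as 15. NaBH4 in THF/EtOH at 0 °C then removes the thione auxiliary reductively, and the route is rejoined at diol 16.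

Step 10 (hydride displacement). The C7 alkoxide could close an oxetane, or hydride could attack sulfur. The fallback sets out from tosylate 17. Finkelstein exchange (NaI, acetone, reflux) gives the primary iodide F3 (named 1R,2S only because iodine changes the CIP priorities). Radical-chain deiodination (Bu3SnH 2 equiv, Et3B/air, PhMe, rt, stannane kept at 0.2 M or above so hydrogen transfer outruns β-scission of the aryloxy group) needs no alkoxide and comes back to the route at 18.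

Step 12 (desilylation next to the acetate). The acetate could be lost, or the electron-rich cinnamyl alcohol could ionize. The fallback sets out from 18. TBAF in THF first gives the free allylic-benzylic diol F4, and Ac2O/pyridine/DMAP converts it into the diacetate F5. Immobilized Candida antarctica lipase B (pH 7 phosphate buffer/MTBE, rt) then hydrolyses only the unhindered primary allylic acetate and arrives directly at target 20.

**Further compounds**
F1 | step 7 | (S)-4-benzyl-3-(2-{4-[(E)-3-(tert-butyldimethylsilyloxy)prop-1-en-1-yl]-2,6-dimethoxyphenoxy}acetyl)-1,3-thiazolidine-2-thione | O=C(COc1c(OC)cc(/C=C/CO[Si](C)(C)C(C)(C)C)cc1OC)N1[C@@H](Cc2ccccc2)CSC1=S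
F2 | step 7 | (S)-4-benzyl-3-[(2S,3R)-2-{4-[(E)-3-(tert-butyldimethylsilyloxy)prop-1-en-1-yl]-2,6-dimethoxyphenoxy}-3-hydroxy-3-(3,4,5-trimethoxyphenyl)propanoyl]-1,3-thiazolidine-2-thione | COc1cc([C@@H](O)[C@@H](C(=O)N3[C@@H](Cc4ccccc4)CSC3=S)Oc2c(OC)cc(/C=C/CO[Si](C)(C)C(C)(C)C)cc2OC)cc(OC)c1OC
F3 | step 10 | (1R,2S)-2-{4-[(E)-3-(tert-butyldimethylsilyloxy)prop-1-en-1-yl]-2,6-dimethoxyphenoxy}-3-iodo-1-(3,4,5-trimethoxyphenyl)propan-1-ol | COc1cc([C@@H](O)[C@@H](CI)Oc2c(OC)cc(/C=C/CO[Si](C)(C)C(C)(C)C)cc2OC)cc(OC)c1OC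
F4 | step 12 | (1R,2R)-2-{4-[(E)-3-hydroxyprop-1-en-1-yl]-2,6-dimethoxyphenoxy}-1-(3,4,5-trimethoxyphenyl)propan-1-ol | COc1cc([C@@H](O)[C@@H](C)Oc2c(OC)cc(/C=C/CO)cc2OC)cc(OC)c1OC
F5 | step 12 | (1R,2R)-2-{4-[(E)-3-acetoxyprop-1-en-1-yl]-2,6-dimethoxyphenoxy}-1-(3,4,5-trimethoxyphenyl)propyl acetate | COc1cc([C@@H](OC(C)=O)[C@@H](C)Oc2c(OC)cc(/C=C/COC(C)=O)cc2OC)cc(OC)c1OC
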